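If we want the most target from the noon flask, we must choose its charge and when to stop it.

| flask | starting material | time |
|---|---|---|
| midnight | 0.400 M |  |
| dawn | 0.160 M |  |
| dusk | 0.200 M |  |
| noon | 0.400 M | 93 min |

| run | time / min | [target] / M |
|---|---|---|
| midnight run | 1.8 | 0.0015 |
| midnight run | 5.3 | 0.0238 |
| midnight run | 10 | 0.0582 |
| midnight run | 16 | 0.0971 |
| midnight run | 23 | 0.1329 |
| midnight run | 31 | 0.1546 |
| dawn run | 1.8 | 0.0011 |
| dawn run | 5.3 | 0.0077 |
| dawn run | 10 | 0.0219 |
| dawn run | 16 | 0.0367 |
| dawn run | 23 | 0.0488 |
| dawn run | 31 | 0.0611 |
| dusk run | 1.8 | 0.0020 |
| dusk run | 5.3 | 0.0104 |
| dusk run | 10 | 0.0282 |
| dusk run | 16 | 0.0450 |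
| dusk run | 23 | 0.0634 |
| dusk run | 31 | 0.0763 |

(scatter of a reading: 0.001 M)

- Overall: starting material -> target.
- Constant volume, constant temperature.
- What is held in complexes is read along with the free species.
- An order is taken over about fifteen percent of the charge, up and down.

- how the opening rate goes with [starting material] round the charge of the midnight run: the exponent of the rate at two percent of starting material gone to target (one fixed amount of target, the same in the runs compared)
- target in the noon run at 93 min, as a share of the starting material charged

The charge first. At 31 min the share of charge read as target is 38.6% at midnight, 38.1% at dusk and 38.2% at dawn, so we keep midnight's charge.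

The stopping time needs more, because a reading of target shows net gain. We follow one molecule and ignore the opening lag. In the midnight run, target rises at 0.00648 M/min between 10 min and 16 min, around 0.0776 M of target, but at 0.00271 M/min between 23 min and 31 min, around 0.144 M, which is slower. As a rough first step we let the earlier window speak for the gain, neglecting loss there, and divide its rate by the charge less that target, which gives 0.0201 /min as the gain chance, the chance per minute that a molecule still in the charge becomes target. At that chance the charge falls exponentially, and at 27.0 min, the middle of the later window, we reckon 0.232 M of it still waiting. The gain reckoned there, less the net rise, divided by the target present, gives 0.0136 /min as the loss chance of a target molecule. Both are readings with scatter. With the charge falling and target lost at these chances, our reckoning puts the maximum near 60.0 min and noon at 39.5% by 93 min. So for yield we would stop near that maximum, but we leave noon to 93 min once, to test the loss.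

The forecast differs from our reckoning, with an order of 0.8 (0.6 to 1.05) and noon at 54% (47% to 62%), on the ground that “Conversion rate against conversion extrapolates to zero”.

The noon flask gives 29.5% and the order is 0.69, so our figure for noon stands 10 percentage points too high.

    2 starting material ⇌ intermediate + starting material (2.106 /M/min, 0.7200 /M/min)
    intermediate → target (0.1788 /min)
    2 starting material ⇌ idle substrate dimer, settled at all times (21.30 /M)
    target → decomposed product (0.01980 /min)

With no loss, the gain chance gives 84.6% by 93 min, and the noon flask shows 34.9% of that, about a third. The main reason for the gap is the conversion of target into decomposed product. The noon run without that step, which otherwise gives 29.5%, reaches 89.8%.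

All runs come from a simulation with constants of no real substance; the scatter is artificial.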